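**Plan**

- Retrosynthetic cuts: the lactone carbonyl is taken back to a methyl acetal whose dihydropyran ring (O1–C2 and C5–C6) comes from a hetero-Diels–Alder reaction; the chain is cut at C2'–C3' (acetylide plus epoxide), at C8'–C9' (acetylide plus Weinreb amide) and at C4'–C5' and C6'–C7' (double aldol).
- Enabling feature: C3'–C8' is a 6-chloro-2,4,6-trideoxyhexose in disguise (C8' at carbonyl level, syn carbinols at C6' and C4', heteroatom-bearing C3'), which an acetaldehyde-dependent aldolase assembles and which rests as a six-membered lactol.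
- Forward, steps 1–9: the lactol ring is made and oxidised, O6' is silylated, the ring is opened, C3'/C4' become an epoxide, and C8' receives the phenylethynyl group and is reduced, saturated and acetylated.
- Forward, steps 10–16: the dihydropyran ring is built separately, its acetylide joins at C3', then Lindlar reduction, acetal-to-lactone conversion and desilylation finish the synthesis.
- Stereochemistry: C4' and C6' from the enzyme, C8' from catalyst-controlled transfer hydrogenation, C6 from the chromium-catalysed cycloaddition, the Z alkene from syn delivery of hydrogen.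

Key step: step 1

Remark: side-chain carbons are numbered C1'–C10' outward from ring carbon C6; lactols 5 and 23 are anomeric mixtures; the acetal carbon of 18–22 is drawn cis as the cycloaddition should deliver it (immaterial, since it becomes the lactone carbonyl); the (1S,2R) chromium catalyst is assumed to show with the ynal the facial sense known for simple aldehydes, otherwise its enantiomer is used.

**Route**

Step 1
Reactants: 1 chloroacetaldehyde; 2 acetaldehyde (two molecules)
Product: 5 (4R,6S)-6-(chloromethyl)tetrahydro-2H-pyran-2,4-diol (anomeric mixture), via (S)-4-chloro-3-hydroxybutanal 3 (not isolated), via open-chain 6-chloro-3,5-dihydroxyhexanal 4 (not isolated)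
Conditions: 2-deoxy-D-ribose-5-phosphate aldolase (E. coli, cell-free extract), 1 and 2 (2.1 equiv) fed slowly, aq. buffer pH 7.2, rt
Reagents that add atoms: none
Why: The active-site lysine of the aldolase forms an enamine from acetaldehyde that adds to chloroacetaldehyde, and the released aldehyde 3 is taken up again as acceptor for a second enamine addition, so that C4'–C5' and C6'–C7' are formed in one pot. The closest known reaction type is exactly this aldolase-catalysed sequential aldol of acetaldehyde with α-substituted acetaldehydes to 2,4,6-trideoxyhexoses, which is established chemistry. The one ring closes by 6-exo-trig hemiacetalisation of the C5 hydroxyl of 4 onto its C1 aldehyde. Both new carbinol centres (C4 and C6 of 5, later C6' and C4') are set by the enzyme, which presents the same enamine face to the bound acceptor in each addition and so gives the 3R,5S syn pattern; the anomeric centre is not controlled and is removed in step 2. The step needs acetaldehyde as the only donor and a stop after two additions, which the donor specificity of the enzyme and the masking of the aldehyde of 4 as the lactol secure; slow feeding keeps the aldehydes below concentrations that inactivate the enzyme.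

Step 2
Reactants: 5 (4R,6S)-6-(chloromethyl)tetrahydro-2H-pyran-2,4-diol
Product: 6 (4R,6S)-6-(chloromethyl)-4-hydroxytetrahydro-2H-pyran-2-one
Conditions: Br2, BaCO3, H2O, 0 °C to rt
Reagents that add atoms: none
Why: Buffered bromine water oxidises the hemiacetal selectively (aldose-to-aldonolactone oxidation) and leaves the secondary carbinol and both stereocentres untouched.

Step 3
Reactants: 6 (4R,6S)-6-(chloromethyl)-4-hydroxytetrahydro-2H-pyran-2-one
Product: 7 (4R,6S)-4-[(tert-butyldimethylsilyl)oxy]-6-(chloromethyl)tetrahydro-2H-pyran-2-one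
Conditions: TBSCl, imidazole, DMF, rt
Reagents that add atoms: tert-butyldimethylsilyl chloride, CC(C)(C)[Si](C)(C)Cl
Why: Standard silylation of the only hydroxyl marks O6' for the rest of the route while O4' stays tied up in the lactone; no stereocentre is affected.

Step 4
Reactants: 7 (4R,6S)-4-[(tert-butyldimethylsilyl)oxy]-6-(chloromethyl)tetrahydro-2H-pyran-2-one
Product: 8 (3R,5S)-3-[(tert-butyldimethylsilyl)oxy]-6-chloro-5-hydroxy-N-methoxy-N-methylhexanamide
Conditions: MeNH(OMe)·HCl, AlMe3, CH2Cl2, 0 °C to rt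
Reagents that add atoms: N,O-dimethylhydroxylamine hydrochloride, CNOC.Cl
Why: Aminolysis of the lactone by the aluminium amide (Weinreb amide formation) opens the ring without touching the silyl ether or the chloride and frees the C4' hydroxyl next to the chloromethyl group.

Step 5
Reactants: 8 (3R,5S)-3-[(tert-butyldimethylsilyl)oxy]-6-chloro-5-hydroxy-N-methoxy-N-methylhexanamide
Product: 9 (3R)-3-[(tert-butyldimethylsilyl)oxy]-N-methoxy-N-methyl-4-[(2S)-oxiran-2-yl]butanamide
Conditions: K2CO3, MeOH, 0 °C to rt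
Reagents that add atoms: none
Why: Intramolecular Williamson closure (3-exo-tet) of the 1,2-chlorohydrin gives the terminal epoxide with C4' unchanged, because only the C3'–Cl bond is broken.

Step 6
Reactants: 9 (3R)-3-[(tert-butyldimethylsilyl)oxy]-N-methoxy-N-methyl-4-[(2S)-oxiran-2-yl]butanamide; 10 phenylacetylene
Product: 12 (5R)-5-[(tert-butyldimethylsilyl)oxy]-6-[(2S)-oxiran-2-yl]-1-phenylhex-1-yn-3-one, via lithium phenylacetylide 11 (not isolated)
Conditions: 10, n-BuLi, THF, −78 °C; then 9, −78 to −20 °C; aq. NH4Cl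
Reagents that add atoms: none
Why: Weinreb ketone synthesis, in which the acetylide adds once through the chelated tetrahedral intermediate, while the epoxide is inert to a lithium acetylide at low temperature without a Lewis acid.

Step 7
Reactants: 12 (5R)-5-[(tert-butyldimethylsilyl)oxy]-6-[(2S)-oxiran-2-yl]-1-phenylhex-1-yn-3-one
Product: 13 (3S,5S)-5-[(tert-butyldimethylsilyl)oxy]-6-[(2S)-oxiran-2-yl]-1-phenylhex-1-yn-3-ol
Conditions: Ru[(S,S)-TsDPEN](p-cymene) (2 mol%), i-PrOH, rt
Reagents that add atoms: none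
Why: Noyori–Ikariya asymmetric transfer hydrogenation of an alkynyl ketone, where the (S,S) catalyst distinguishes alkynyl from alkyl and delivers hydride to one carbonyl face under reagent control, setting C8' as the (S)-propargylic carbinol, anti to the C6' silyl ether.

Step 8
Reactants: 13 (3S,5S)-5-[(tert-butyldimethylsilyl)oxy]-6-[(2S)-oxiran-2-yl]-1-phenylhex-1-yn-3-ol
Product: 14 (3R,5S)-5-[(tert-butyldimethylsilyl)oxy]-6-[(2S)-oxiran-2-yl]-1-phenylhexan-3-ol
Conditions: H2 (1 atm), 10% Pd/C, EtOAc, rt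
Reagents that add atoms: none
Why: Heterogeneous hydrogenation saturates the aryl alkyne to the 2-phenylethyl group without changing the C8' configuration (only its descriptor changes), and the silyl ether and aliphatic epoxide should tolerate neutral Pd/C.

Step 9
Reactants: 14 (3R,5S)-5-[(tert-butyldimethylsilyl)oxy]-6-[(2S)-oxiran-2-yl]-1-phenylhexan-3-ol
Product: 15 (3R,5S)-5-[(tert-butyldimethylsilyl)oxy]-6-[(2S)-oxiran-2-yl]-1-phenylhexan-3-yl acetate
Conditions: Ac2O, pyridine, DMAP (cat.), CH2Cl2, 0 °C to rt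
Reagents that add atoms: acetic anhydride, CC(=O)OC(C)=O
Why: DMAP-catalysed acylation of the single free hydroxyl installs the C8' acetate of the target.

Step 10
Reactants: 16 3-(trimethylsilyl)prop-2-ynal; 17 (E)-1-methoxybuta-1,3-diene
Product: 18 (2R,6S)-2-methoxy-6-[(trimethylsilyl)ethynyl]-5,6-dihydro-2H-pyran
Conditions: CrCl(L) (3 mol%), L = (1S,2R)-1-{[3-(1-adamantyl)-5-methyl-2-oxidobenzylidene]amino}indan-2-olate, 4 Å MS, neat, 0 °C to rt
Reagents that add atoms: none
Why: Catalytic enantioselective hetero-Diels–Alder reaction of an ynal with an electron-rich diene, in which the chiral chromium Lewis acid blocks one aldehyde face to set C6 as (S) and the endo mode gives the cis 2,6-acetal.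

Step 11
Reactants: 18 (2R,6S)-2-methoxy-6-[(trimethylsilyl)ethynyl]-5,6-dihydro-2H-pyran
Product: 19 (2R,6S)-6-ethynyl-2-methoxy-5,6-dihydro-2H-pyran
Conditions: K2CO3 (cat.), MeOH, 0 °C
Reagents that add atoms: none
Why: Base-catalysed methanolysis of the alkynylsilane (protodesilylation) frees the terminal alkyne without affecting the mixed acetal.

Step 12
Reactants: 15 (3R,5S)-5-[(tert-butyldimethylsilyl)oxy]-6-[(2S)-oxiran-2-yl]-1-phenylhexan-3-yl acetate; 19 (2R,6S)-6-ethynyl-2-methoxy-5,6-dihydro-2H-pyran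
Product: 21 (3R,5R,7R)-5-[(tert-butyldimethylsilyl)oxy]-7-hydroxy-10-[(2S,6R)-6-methoxy-3,6-dihydro-2H-pyran-2-yl]-1-phenyldec-9-yn-3-yl acetate, via lithium acetylide 20 (not isolated)
Conditions: 19 (1.5 equiv), n-BuLi, THF, −78 °C; BF3·OEt2; then 15, −78 °C; aq. NH4Cl
Reagents that add atoms: none
Why: Yamaguchi–Hirao alkynylation, in which the BF3-activated terminal epoxide is opened at its unsubstituted carbon by the alkynyl borate, so that C2'–C3' forms and C4' keeps its configuration as the free carbinol.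

Step 13
Reactants: 21 (3R,5R,7R)-5-[(tert-butyldimethylsilyl)oxy]-7-hydroxy-10-[(2S,6R)-6-methoxy-3,6-dihydro-2H-pyran-2-yl]-1-phenyldec-9-yn-3-yl acetate
Product: 22 (3R,5R,7R,9Z)-5-[(tert-butyldimethylsilyl)oxy]-7-hydroxy-10-[(2S,6R)-6-methoxy-3,6-dihydro-2H-pyran-2-yl]-1-phenyldec-9-en-3-yl acetate
Conditions: H2 (1 atm), Pd/CaCO3 poisoned with Pb(OAc)2, quinoline, EtOAc, rt
Reagents that add atoms: none
Why: Lindlar semihydrogenation adds hydrogen syn to the alkyne and gives the (Z)-C1'=C2' alkene, while the ring alkene is not reduced by the poisoned catalyst.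

Step 14
Reactants: 22 (3R,5R,7R,9Z)-5-[(tert-butyldimethylsilyl)oxy]-7-hydroxy-10-[(2S,6R)-6-methoxy-3,6-dihydro-2H-pyran-2-yl]-1-phenyldec-9-en-3-yl acetate
Product: 23 (3R,5R,7R,9Z)-5-[(tert-butyldimethylsilyl)oxy]-7-hydroxy-10-[(2S)-6-hydroxy-3,6-dihydro-2H-pyran-2-yl]-1-phenyldec-9-en-3-yl acetate (anomeric mixture)
Conditions: PPTS (cat.), acetone/H2O, rt
Reagents that add atoms: water, O
Why: Mild acid hydrolysis of the allylic mixed acetal through its conjugated oxocarbenium ion gives the lactol, while the silyl ether and acetate persist.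

Step 15
Reactants: 23 (3R,5R,7R,9Z)-5-[(tert-butyldimethylsilyl)oxy]-7-hydroxy-10-[(2S)-6-hydroxy-3,6-dihydro-2H-pyran-2-yl]-1-phenyldec-9-en-3-yl acetate
Product: 24 (3R,5R,7R,9Z)-5-[(tert-butyldimethylsilyl)oxy]-7-hydroxy-10-[(2S)-6-oxo-3,6-dihydro-2H-pyran-2-yl]-1-phenyldec-9-en-3-yl acetate
Conditions: MnO2 (activated, excess), CH2Cl2, rt
Reagents that add atoms: none
Why: MnO2 oxidises the allylic hemiacetal chemoselectively to the α,β-unsaturated δ-lactone, whereas the homoallylic C4' alcohol is not activated and should be left alone.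

Step 16
Reactants: 24 (3R,5R,7R,9Z)-5-[(tert-butyldimethylsilyl)oxy]-7-hydroxy-10-[(2S)-6-oxo-3,6-dihydro-2H-pyran-2-yl]-1-phenyldec-9-en-3-yl acetate
Product: 25 (6S)-6-[(1Z,4R,6R,8R)-8-acetoxy-4,6-dihydroxy-10-phenyldec-1-en-1-yl]-5,6-dihydro-2H-pyran-2-one (target)
Conditions: HF·pyridine, pyridine, THF, 0 °C to rt
Reagents that add atoms: none
Why: Fluoride-mediated desilylation under buffered acidic conditions removes the silyl ether without acyl migration or lactone opening and reveals the C6' hydroxyl.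

**Compound list**

1 | chloroacetaldehyde | ClCC=O | starting material
2 | acetaldehyde | CC=O | starting material
3 | (S)-4-chloro-3-hydroxybutanal | O=CC[C@H](O)CCl | intermediate
4 | (3R,5S)-6-chloro-3,5-dihydroxyhexanal | O=CC[C@H](O)C[C@H](O)CCl | intermediate
5 | (4R,6S)-6-(chloromethyl)tetrahydro-2H-pyran-2,4-diol (anomeric mixture) | OC1C[C@H](O)C[C@@H](CCl)O1 | intermediate
6 | (4R,6S)-6-(chloromethyl)-4-hydroxytetrahydro-2H-pyran-2-one | O=C1C[C@H](O)C[C@@H](CCl)O1 | intermediate
7 | (4R,6S)-4-[(tert-butyldimethylsilyl)oxy]-6-(chloromethyl)tetrahydro-2H-pyran-2-one | O=C1C[C@H](O[Si](C)(C)C(C)(C)C)C[C@@H](CCl)O1 | intermediate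
8 | (3R,5S)-3-[(tert-butyldimethylsilyl)oxy]-6-chloro-5-hydroxy-N-methoxy-N-methylhexanamide | CON(C)C(=O)C[C@H](O[Si](C)(C)C(C)(C)C)C[C@H](O)CCl | intermediate
9 | (3R)-3-[(tert-butyldimethylsilyl)oxy]-N-methoxy-N-methyl-4-[(2S)-oxiran-2-yl]butanamide | CON(C)C(=O)C[C@H](O[Si](C)(C)C(C)(C)C)C[C@H]1CO1 | intermediate
10 | phenylacetylene | C#Cc1ccccc1 | starting material
11 | lithium phenylacetylide | [Li]C#Cc1ccccc1 | intermediate
12 | (5R)-5-[(tert-butyldimethylsilyl)oxy]-6-[(2S)-oxiran-2-yl]-1-phenylhex-1-yn-3-one | O=C(C#Cc1ccccc1)C[C@H](O[Si](C)(C)C(C)(C)C)C[C@H]1CO1 | intermediate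
13 | (3S,5S)-5-[(tert-butyldimethylsilyl)oxy]-6-[(2S)-oxiran-2-yl]-1-phenylhex-1-yn-3-ol | O[C@H](C#Cc1ccccc1)C[C@H](O[Si](C)(C)C(C)(C)C)C[C@H]1CO1 | intermediate
14 | (3R,5S)-5-[(tert-butyldimethylsilyl)oxy]-6-[(2S)-oxiran-2-yl]-1-phenylhexan-3-ol | O[C@H](CCc1ccccc1)C[C@H](O[Si](C)(C)C(C)(C)C)C[C@H]1CO1 | intermediate
15 | (3R,5S)-5-[(tert-butyldimethylsilyl)oxy]-6-[(2S)-oxiran-2-yl]-1-phenylhexan-3-yl acetate | CC(=O)O[C@H](CCc1ccccc1)C[C@H](O[Si](C)(C)C(C)(C)C)C[C@H]1CO1 | intermediate
16 | 3-(trimethylsilyl)prop-2-ynal | C[Si](C)(C)C#CC=O | starting material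
17 | (E)-1-methoxybuta-1,3-diene | CO/C=C/C=C | starting material
18 | (2R,6S)-2-methoxy-6-[(trimethylsilyl)ethynyl]-5,6-dihydro-2H-pyran (cis) | CO[C@H]1C=CC[C@@H](C#C[Si](C)(C)C)O1 | intermediate
19 | (2R,6S)-6-ethynyl-2-methoxy-5,6-dihydro-2H-pyran | CO[C@H]1C=CC[C@@H](C#C)O1 | intermediate
20 | lithium acetylide of 19 | CO[C@H]1C=CC[C@@H](C#C[Li])O1 | intermediate
21 | (3R,5R,7R)-5-[(tert-butyldimethylsilyl)oxy]-7-hydroxy-10-[(2S,6R)-6-methoxy-3,6-dihydro-2H-pyran-2-yl]-1-phenyldec-9-yn-3-yl acetate | CC(=O)O[C@H](CCc1ccccc1)C[C@H](O[Si](C)(C)C(C)(C)C)C[C@H](O)CC#C[C@@H]1CC=C[C@H](OC)O1 | intermediate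
22 | (3R,5R,7R,9Z)-5-[(tert-butyldimethylsilyl)oxy]-7-hydroxy-10-[(2S,6R)-6-methoxy-3,6-dihydro-2H-pyran-2-yl]-1-phenyldec-9-en-3-yl acetate | CC(=O)O[C@H](CCc1ccccc1)C[C@H](O[Si](C)(C)C(C)(C)C)C[C@H](O)C/C=C\[C@@H]1CC=C[C@H](OC)O1 | intermediate
23 | (3R,5R,7R,9Z)-5-[(tert-butyldimethylsilyl)oxy]-7-hydroxy-10-[(2S)-6-hydroxy-3,6-dihydro-2H-pyran-2-yl]-1-phenyldec-9-en-3-yl acetate (anomeric mixture) | CC(=O)O[C@H](CCc1ccccc1)C[C@H](O[Si](C)(C)C(C)(C)C)C[C@H](O)C/C=C\[C@@H]1CC=CC(O)O1 | intermediate
24 | (3R,5R,7R,9Z)-5-[(tert-butyldimethylsilyl)oxy]-7-hydroxy-10-[(2S)-6-oxo-3,6-dihydro-2H-pyran-2-yl]-1-phenyldec-9-en-3-yl acetate | CC(=O)O[C@H](CCc1ccccc1)C[C@H](O[Si](C)(C)C(C)(C)C)C[C@H](O)C/C=C\[C@@H]1CC=CC(=O)O1 | intermediate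
25 | (6S)-6-[(1Z,4R,6R,8R)-8-acetoxy-4,6-dihydroxy-10-phenyldec-1-en-1-yl]-5,6-dihydro-2H-pyran-2-one | CC(=O)O[C@H](CCc1ccccc1)C[C@H](O)C[C@H](O)C/C=C\[C@@H]1CC=CC(=O)O1 | target

**Step count and risks**

Total step count: 16. Longest linear sequence: 14 (steps 1–9 and 12–16); steps 10–11 make the alkyne partner.

Steps most likely to fail:

1. Step 12 (epoxide alkynylation). BF3 may ionise the allylic mixed acetal of the nucleophile, leading to self-condensation or loss of methoxide, and the borate may attack the acetate, so that the epoxide is not cleanly consumed. Fallback: move the cycloaddition behind the coupling, so that only a robust propargylic acetal meets the Lewis acid. It sets out from 15. Opening with the lithium acetylide of 3,3-diethoxyprop-1-yne (C#CC(OCC)OCC; n-BuLi, BF3·OEt2, THF, −78 °C) should give (3R,5R,7R)-5-[(tert-butyldimethylsilyl)oxy]-11,11-diethoxy-7-hydroxy-1-phenylundec-9-yn-3-yl acetate F1. Mild hydrolysis of the diethyl acetal (acidic resin, wet acetone) should give the ynal (3R,5R,7R)-5-[(tert-butyldimethylsilyl)oxy]-7-hydroxy-11-oxo-1-phenylundec-9-yn-3-yl acetate F2. The hetero-Diels–Alder reaction of F2 with 17 under the chromium catalyst of step 10 then builds the dihydropyran on the full chain under catalyst control and comes back to the route at 21.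

2. Step 8 (alkyne hydrogenation beside the epoxide). Reductive opening of the epoxide on palladium, or redox isomerisation of the intermediate allylic alcohol to the ketone, would erode material and the C8' centre. Fallback: carry the chlorohydrin, not the epoxide, through the reductions. It sets out from 8. Excess lithium phenylacetylide should give (5R,7S)-5-[(tert-butyldimethylsilyl)oxy]-8-chloro-7-hydroxy-1-phenyloct-1-yn-3-one F3. The transfer hydrogenation of step 7 should give (3S,5S,7S)-5-[(tert-butyldimethylsilyl)oxy]-8-chloro-1-phenyloct-1-yne-3,7-diol F4. Hydrogenation over Pd/C, to which a primary alkyl chloride is robust, should give (3R,5S,7S)-5-[(tert-butyldimethylsilyl)oxy]-8-chloro-1-phenyloctane-3,7-diol F5. K2CO3 in MeOH then closes the epoxide and comes back to the route at 14.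

3. Step 14 (acetal hydrolysis). The liberated lactol can ring-open to the (Z)-hydroxy enal, which may isomerise or decompose before oxidation, and hydrolysis may be incomplete under conditions mild enough for the silyl ether. Fallback: avoid the free lactol. It sets out from 22. Silylation of the C4' hydroxyl (TBSOTf, 2,6-lutidine) should give (3R,5S,7R,9Z)-5,7-bis[(tert-butyldimethylsilyl)oxy]-10-[(2S,6R)-6-methoxy-3,6-dihydro-2H-pyran-2-yl]-1-phenyldec-9-en-3-yl acetate F6. Direct oxidation of the allylic acetal with pyridinium chlorochromate (C5H5NH[CrO3Cl], CH2Cl2) should give the lactone (3R,5S,7R,9Z)-5,7-bis[(tert-butyldimethylsilyl)oxy]-10-[(2S)-6-oxo-3,6-dihydro-2H-pyran-2-yl]-1-phenyldec-9-en-3-yl acetate F7. HF·pyridine then removes both silyl groups and comes back to the route at 25.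

Further compounds
F1 | step 12 | (3R,5R,7R)-5-[(tert-butyldimethylsilyl)oxy]-11,11-diethoxy-7-hydroxy-1-phenylundec-9-yn-3-yl acetate | CC(=O)O[C@H](CCc1ccccc1)C[C@H](O[Si](C)(C)C(C)(C)C)C[C@H](O)CC#CC(OCC)OCC
F2 | step 12 | (3R,5R,7R)-5-[(tert-butyldimethylsilyl)oxy]-7-hydroxy-11-oxo-1-phenylundec-9-yn-3-yl acetate | CC(=O)O[C@H](CCc1ccccc1)C[C@H](O[Si](C)(C)C(C)(C)C)C[C@H](O)CC#CC=O
F3 | step 8 | (5R,7S)-5-[(tert-butyldimethylsilyl)oxy]-8-chloro-7-hydroxy-1-phenyloct-1-yn-3-one | O=C(C#Cc1ccccc1)C[C@H](O[Si](C)(C)C(C)(C)C)C[C@H](O)CCl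
F4 | step 8 | (3S,5S,7S)-5-[(tert-butyldimethylsilyl)oxy]-8-chloro-1-phenyloct-1-yne-3,7-diol | O[C@H](C#Cc1ccccc1)C[C@H](O[Si](C)(C)C(C)(C)C)C[C@H](O)CCl
F5 | step 8 | (3R,5S,7S)-5-[(tert-butyldimethylsilyl)oxy]-8-chloro-1-phenyloctane-3,7-diol | O[C@H](CCc1ccccc1)C[C@H](O[Si](C)(C)C(C)(C)C)C[C@H](O)CCl
F6 | step 14 | (3R,5S,7R,9Z)-5,7-bis[(tert-butyldimethylsilyl)oxy]-10-[(2S,6R)-6-methoxy-3,6-dihydro-2H-pyran-2-yl]-1-phenyldec-9-en-3-yl acetate | CC(=O)O[C@H](CCc1ccccc1)C[C@H](O[Si](C)(C)C(C)(C)C)C[C@H](O[Si](C)(C)C(C)(C)C)C/C=C\[C@@H]1CC=C[C@H](OC)O1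
F7 | step 14 | (3R,5S,7R,9Z)-5,7-bis[(tert-butyldimethylsilyl)oxy]-10-[(2S)-6-oxo-3,6-dihydro-2H-pyran-2-yl]-1-phenyldec-9-en-3-yl acetate | CC(=O)O[C@H](CCc1ccccc1)C[C@H](O[Si](C)(C)C(C)(C)C)C[C@H](O[Si](C)(C)C(C)(C)C)C/C=C\[C@@H]1CC=CC(=O)O1
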